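Everything hinges on disconnecting C6–C7 together with the C8–CH3 bond. C7 is a bare methylene flanked by the methyl-bearing stereocentre C8 and by C6, the quaternary carbon of the 3,6-dihydro-1,2-dioxine ring, so a single carbon–metal bond at C7 can serve twice: making it sets C8, consuming it forges C6–C7. In one operation a chiral zirconocene adds methyl and aluminium across (S)-4-ethyloct-1-ene and the resulting alane is cross-coupled, through zinc and palladium, with a (Z)-3-iodopent-2-enyl silyl ether. The Z geometry of the coupled allylic ether is later translated into the C6 configuration (epoxidation, then hydrogen peroxide opening with inversion); the peroxide ring is closed last.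

Key step: step 4

Atom numbers: C1–C14 follow the acid chain of the target (C1 = CO2H, C3 and C6 = ring carbons bound to oxygen, C7–C14 = octyl chain).
Assumption: (+)-bis(1-neomenthylindenyl)zirconium dichloride is taken to be the antipode that gives the (S)-configured β-carbon when CH2–Al > chain > new alkyl, with AlEt3 and with AlMe3 alike; an oxidised aliquot would confirm the sign before scale-up.

Step 1
Reactants: 1 hex-1-ene; 2 triethylaluminium; 3 vinyl bromide
Product: 5 (4S)-4-ethyloct-1-ene, via ethylhexyl diethylalane 4 (not isolated)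
Conditions: AlEt3, (+)-bis(1-neomenthylindenyl)zirconium dichloride (cat.), CH2Cl2, 0 °C to rt; volatiles removed; Zn(OTf)2, DMF, 70 °C; then CH2=CHBr, Pd(DPEphos)Cl2 (cat.), iBu2AlH (cat.), rt
Reagents that add atoms: triethylaluminium (2), CC[Al](CC)CC; vinyl bromide (3), C=CBr
Why: Zirconium-catalysed asymmetric carboalumination (ethylalumination) of a terminal alkene should put ethyl on C2 of hexene and aluminium on C1, the chiral indenyl ligands choosing the alkene face and so setting the future C10 centre, after which the primary alane is vinylated in the same flask by zinc-mediated, palladium-catalysed Negishi coupling that does not touch the new centre.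

Step 2
Reactants: 6 pent-2-yn-1-ol
Product: 8 (2Z)-3-iodopent-2-en-1-ol, via cyclic alkenylalanate 7 (not isolated)
Conditions: NaAlH2(OCH2CH2OMe)2, THF, 0 °C; then I2, THF, −78 °C to 0 °C
Reagents that add atoms: iodine, II
Why: trans-Hydroalumination of the propargylic alkoxide (hydride to C2, aluminium to C3 inside a five-membered oxa-alanate) followed by iodinolysis of the C–Al bond with retention should give only the Z-iodide, with iodine and CH2OH cis.

Step 3
Reactants: 8 (2Z)-3-iodopent-2-en-1-ol
Product: 9 tert-butyl{[(2Z)-3-iodopent-2-en-1-yl]oxy}dimethylsilane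
Conditions: TBSCl, imidazole, CH2Cl2, 0 °C to rt
Reagents that add atoms: tert-butyldimethylsilyl chloride, CC(C)(C)[Si](C)(C)Cl
Why: Routine silylation of a primary allylic alcohol; the ether keeps the hydroxyl from quenching the alane and zinc species of step 4 and leaves the alkene geometry untouched.

Step 4
Reactants: 5 (4S)-4-ethyloct-1-ene; 10 trimethylaluminium; 9 tert-butyl{[(2Z)-3-iodopent-2-en-1-yl]oxy}dimethylsilane
Product: 12 tert-butyl{[(2Z,5S,7S)-3,7-diethyl-5-methylundec-2-en-1-yl]oxy}dimethylsilane, via primary alane 11 (not isolated)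
Conditions: AlMe3, (+)-bis(1-neomenthylindenyl)zirconium dichloride (cat.), (MeAlO)n (cat.), CH2Cl2, 0 °C to rt; volatiles removed; Zn(OTf)2, DMF, 70 °C; then 9, Pd(DPEphos)Cl2 (cat.), iBu2AlH (cat.), rt
Reagents that add atoms: trimethylaluminium (10), C[Al](C)C
Why: AlMe3 converts the zirconium dichloride into a chiral cationic methylzirconocene that inserts the terminal alkene of 5 with methyl going to C8 and zirconium to terminal C7, exchange with aluminium releasing primary alane 11; Zn(OTf)2 in DMF then passes the alkyl group to zinc, zerovalent palladium (from Pd(DPEphos)Cl2 and iBu2AlH) inserts into the C–I bond of 9, and transmetalation followed by reductive elimination forms C6–C7. The closest known reaction type is the zirconium-catalysed asymmetric carboalumination of terminal alkenes run in tandem with palladium-catalysed Negishi cross-coupling of the alane to an alkenyl halide. No ring is closed. The one new stereocentre, C8, is controlled by the catalyst, whose chiral indenyl ligands select the alkene face; the homoallylic C10 centre carries ethyl and butyl, almost equal in size, and should add no bias of its own. The step needs face selectivity at C8, metal on the terminal carbon, transfer of the isoalkyl and not a methyl group, and retention of the Z geometry: 5 is an unhindered monosubstituted alkene flanked only by CH2 (the best substrate class for this catalyst), the primary C7–metal bond is unhindered, excess AlMe3 is pumped off before zinc is added and the alane is used in excess over 9, and oxidative addition and reductive elimination at sp2 carbon keep the geometry.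

Step 5
Reactants: 12 tert-butyl{[(2Z,5S,7S)-3,7-diethyl-5-methylundec-2-en-1-yl]oxy}dimethylsilane
Product: 13 (2Z,5S,7S)-3,7-diethyl-5-methylundec-2-en-1-ol
Conditions: Bu4NF, THF, 0 °C
Reagents that add atoms: none
Why: Fluoride-induced cleavage of the silyl ether (strong Si–F bond) frees the allylic hydroxyl needed to direct the epoxidation; no stereocentre or alkene is affected.

Step 6
Reactants: 13 (2Z,5S,7S)-3,7-diethyl-5-methylundec-2-en-1-ol
Product: 14 [(2R,3S)-3-ethyl-3-[(2S,4S)-4-ethyl-2-methyloctyl]oxiran-2-yl]methanol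
Conditions: Ti(OiPr)4 (cat.), D-(−)-diisopropyl tartrate (cat.), t-BuOOH, 4 Å molecular sieves, CH2Cl2, −20 °C
Reagents that add atoms: tert-butyl hydroperoxide, CC(C)(C)OO
Why: Katsuki–Sharpless asymmetric epoxidation: the allylic alkoxide and the alkyl peroxide bound to the titanium tartrate complex deliver oxygen to one alkene face, D-(−)-tartrate giving the (2R,3S)-epoxide from this 3,3-disubstituted (Z)-allylic alcohol, and the syn addition keeps the C7 chain and CH2OH cis, so C6 is (S) at this stage and C5 is set as well.

Step 7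
Reactants: 14 [(2R,3S)-3-ethyl-3-[(2S,4S)-4-ethyl-2-methyloctyl]oxiran-2-yl]methanol
Product: 15 (2R,3R,5S,7S)-3,7-diethyl-3-hydroperoxy-5-methylundecane-1,2-diol
Conditions: H2O2 (anhydrous, in Et2O), H3PMo12O40 (cat.), Et2O, rt
Reagents that add atoms: hydrogen peroxide, OO
Why: Acid-catalysed perhydrolysis of a trisubstituted epoxide: hydrogen peroxide should attack the activated epoxide at tertiary C6, the carbon best able to carry positive charge, anti to the leaving oxygen, so C6 is inverted to the (R) configuration of the target while C5 is untouched.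

Step 8
Reactants: 15 (2R,3R,5S,7S)-3,7-diethyl-3-hydroperoxy-5-methylundecane-1,2-diol
Product: 16 (2R,3R,5S,7S)-3-[(tert-butyldimethylsilyl)peroxy]-3,7-diethyl-5-methylundecane-1,2-diol
Conditions: TBSCl, Et3N, CH2Cl2, −20 °C
Reagents that add atoms: tert-butyldimethylsilyl chloride, CC(C)(C)[Si](C)(C)Cl
Why: Chemoselective O-silylation (silyl peroxide formation): the hydroperoxide, several pKa units more acidic than the hydroxyls and an α-effect nucleophile, should be the only group silylated by the bulky chlorosilane under triethylamine without a nucleophilic catalyst, which masks it for steps 9–13.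

Step 9
Reactants: 16 (2R,3R,5S,7S)-3-[(tert-butyldimethylsilyl)peroxy]-3,7-diethyl-5-methylundecane-1,2-diol
Product: 17 (2R,4S,6S)-2-[(tert-butyldimethylsilyl)peroxy]-2,6-diethyl-4-methyldecanal
Conditions: NaIO4, THF/pH 7 buffer, 0 °C
Reagents that add atoms: none
Why: Periodate (Malaprade) glycol cleavage through a cyclic periodate ester removes the CH2OH carbon as formaldehyde and leaves the C5 aldehyde; the silyl peroxide is inert to periodate and quaternary C6 cannot epimerise.

Step 10
Reactants: 18 methyl 2-[bis(2,2,2-trifluoroethoxy)phosphoryl]acetate; 19 iodoethane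
Product: 20 methyl 2-[bis(2,2,2-trifluoroethoxy)phosphoryl]butanoate (racemic)
Conditions: KOtBu, THF, 0 °C; then EtI, 0 °C to rt
Reagents that add atoms: iodoethane (19), CCI
Why: C-Alkylation (SN2) of the stabilised phosphonoacetate anion with a primary iodide gives the α-ethyl Still–Gennari reagent; its stereocentre is irrelevant because it becomes sp2 in step 11.

Step 11
Reactants: 17 (2R,4S,6S)-2-[(tert-butyldimethylsilyl)peroxy]-2,6-diethyl-4-methyldecanal; 20 methyl 2-[bis(2,2,2-trifluoroethoxy)phosphoryl]butanoate
Product: 21 methyl (2Z,4R,6S,8S)-4-[(tert-butyldimethylsilyl)peroxy]-2,4,8-triethyl-6-methyldodec-2-enoate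
Conditions: KN(SiMe3)2, 18-crown-6, THF, −78 °C
Reagents that add atoms: phosphonate 20, CCC(C(=O)OC)P(=O)(OCC(F)(F)F)OCC(F)(F)F
Why: Still–Gennari variant of the Horner–Wadsworth–Emmons olefination: with the electron-poor bis(trifluoroethyl) phosphonate and a dissociated potassium counter-ion the kinetically formed adduct eliminates faster than it reverts, which should give the Z-trisubstituted enoate with C6 and the ester carbon cis, the geometry the ring closure needs.

Step 12
Reactants: 21 methyl (2Z,4R,6S,8S)-4-[(tert-butyldimethylsilyl)peroxy]-2,4,8-triethyl-6-methyldodec-2-enoate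
Product: 22 (2Z,4R,6S,8S)-4-[(tert-butyldimethylsilyl)peroxy]-2,4,8-triethyl-6-methyldodec-2-en-1-ol
Conditions: iBu2AlH, CH2Cl2, −78 °C
Reagents that add atoms: none
Why: Low-temperature aluminium hydride 1,2-reduction of an α,β-unsaturated ester to the allylic alcohol; the hindered silyl peroxide and the alkene geometry should survive at −78 °C.

Step 13
Reactants: 22 (2Z,4R,6S,8S)-4-[(tert-butyldimethylsilyl)peroxy]-2,4,8-triethyl-6-methyldodec-2-en-1-ol
Product: 23 (2Z,4R,6S,8S)-4-[(tert-butyldimethylsilyl)peroxy]-2,4,8-triethyl-6-methyldodec-2-enal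
Conditions: Dess–Martin periodinane, pyridine, CH2Cl2, 0 °C
Reagents that add atoms: none
Why: Dess–Martin oxidation of an allylic alcohol under buffered, non-isomerising conditions should give the Z-enal without touching the peroxide.

Step 14
Reactants: 23 (2Z,4R,6S,8S)-4-[(tert-butyldimethylsilyl)peroxy]-2,4,8-triethyl-6-methyldodec-2-enal
Product: 26 (6R)-4,6-diethyl-6-[(2S,4S)-4-ethyl-2-methyloctyl]-3-methoxy-3,6-dihydro-1,2-dioxine (both C3 epimers), via hydroperoxy enal 24 (not isolated), via ring peroxyhemiacetal 25 (not isolated)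
Conditions: camphorsulfonic acid (cat.), MeOH, 0 °C to rt
Reagents that add atoms: methanol, CO
Why: Acid-catalysed methanolysis of the silyl peroxide frees the hydroperoxide, which the Z-alkene holds next to the aldehyde so that it adds to it (6-exo-trig peroxyhemiacetal formation), and acetal exchange with methanol then gives the methyl peroxyacetal; its C3 configuration does not matter because C3 becomes planar in step 15.

Step 15
Reactants: 26 (6R)-4,6-diethyl-6-[(2S,4S)-4-ethyl-2-methyloctyl]-3-methoxy-3,6-dihydro-1,2-dioxine; 27 tert-butyl[(1-methoxyethenyl)oxy]dimethylsilane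
Product: 28 methyl 2-[(3R,6R)-4,6-diethyl-6-[(2S,4S)-4-ethyl-2-methyloctyl]-3,6-dihydro-1,2-dioxin-3-yl]acetate
Conditions: Me3SiOTf (cat.), CH2Cl2, −78 °C; chromatographic separation from the C3 epimer
Reagents that add atoms: ketene acetal 27, C=C(OC)O[Si](C)(C)C(C)(C)C
Why: Mukaiyama-type substitution of a cyclic peroxyacetal: the silyl triflate ionises the allylic peroxyacetal to a ring peroxycarbenium ion that the silyl ketene acetal should attack at C3, the oxygen-bearing terminus, but since the two faces differ only in the ethyl and octyl groups on distant C6 no useful bias is expected, so C3 is formed without control and the (3R) ester is to be separated from its C3 epimer by chromatography.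

Step 16
Reactants: 28 methyl 2-[(3R,6R)-4,6-diethyl-6-[(2S,4S)-4-ethyl-2-methyloctyl]-3,6-dihydro-1,2-dioxin-3-yl]acetate
Product: 29 2-[(3R,6R)-4,6-diethyl-6-[(2S,4S)-4-ethyl-2-methyloctyl]-3,6-dihydro-1,2-dioxin-3-yl]acetic acid
Conditions: LiOH, THF/H2O, 0 °C; then 1 M HCl to pH 3
Reagents that add atoms: lithium hydroxide, [Li+].[OH-]
Why: Saponification by acyl–oxygen cleavage with cold LiOH; the dialkyl peroxide tolerates hydroxide and low temperature with short contact should prevent β-elimination of the peroxide from the ester enolate, so C3 is retained.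

Compound list
1 | hex-1-ene | CCCCC=C | starting material
2 | triethylaluminium | CC[Al](CC)CC | starting material
3 | vinyl bromide | C=CBr | starting material
4 | diethyl[(2S)-2-ethylhexyl]alumane | CCCC[C@H](CC)C[Al](CC)CC | intermediate
5 | (4S)-4-ethyloct-1-ene | CCCC[C@H](CC)CC=C | intermediate
6 | pent-2-yn-1-ol | CCC#CCO | starting material
7 | sodium 3-ethyl-2,2-bis(2-methoxyethoxy)-2,5-dihydro-1,2-oxaalumol-2-uide | [Na+].CCC1=CCO[Al-]1(OCCOC)OCCOC | intermediate
8 | (2Z)-3-iodopent-2-en-1-ol | CC/C(I)=C/CO | intermediate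
9 | tert-butyl{[(2Z)-3-iodopent-2-en-1-yl]oxy}dimethylsilane | CC/C(I)=C/CO[Si](C)(C)C(C)(C)C | intermediate
10 | trimethylaluminium | C[Al](C)C | starting material
11 | [(2S,4S)-4-ethyl-2-methyloctyl]dimethylalumane | CCCC[C@H](CC)C[C@H](C)C[Al](C)C | intermediate
12 | tert-butyl{[(2Z,5S,7S)-3,7-diethyl-5-methylundec-2-en-1-yl]oxy}dimethylsilane | CCCC[C@H](CC)C[C@H](C)C/C(CC)=C\CO[Si](C)(C)C(C)(C)C | intermediate
13 | (2Z,5S,7S)-3,7-diethyl-5-methylundec-2-en-1-ol | CCCC[C@H](CC)C[C@H](C)C/C(CC)=C\CO | intermediate
14 | [(2R,3S)-3-ethyl-3-[(2S,4S)-4-ethyl-2-methyloctyl]oxiran-2-yl]methanol | CCCC[C@H](CC)C[C@H](C)C[C@]1(CC)O[C@@H]1CO | intermediate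
15 | (2R,3R,5S,7S)-3,7-diethyl-3-hydroperoxy-5-methylundecane-1,2-diol | CCCC[C@H](CC)C[C@H](C)C[C@@](CC)(OO)[C@H](O)CO | intermediate
16 | (2R,3R,5S,7S)-3-[(tert-butyldimethylsilyl)peroxy]-3,7-diethyl-5-methylundecane-1,2-diol | CCCC[C@H](CC)C[C@H](C)C[C@@](CC)(OO[Si](C)(C)C(C)(C)C)[C@H](O)CO | intermediate
17 | (2R,4S,6S)-2-[(tert-butyldimethylsilyl)peroxy]-2,6-diethyl-4-methyldecanal | CCCC[C@H](CC)C[C@H](C)C[C@@](CC)(OO[Si](C)(C)C(C)(C)C)C=O | intermediate
18 | methyl 2-[bis(2,2,2-trifluoroethoxy)phosphoryl]acetate | COC(=O)CP(=O)(OCC(F)(F)F)OCC(F)(F)F | starting material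
19 | iodoethane | CCI | starting material
20 | methyl 2-[bis(2,2,2-trifluoroethoxy)phosphoryl]butanoate (racemic) | CCC(C(=O)OC)P(=O)(OCC(F)(F)F)OCC(F)(F)F | intermediate
21 | methyl (2Z,4R,6S,8S)-4-[(tert-butyldimethylsilyl)peroxy]-2,4,8-triethyl-6-methyldodec-2-enoate | CCCC[C@H](CC)C[C@H](C)C[C@@](CC)(OO[Si](C)(C)C(C)(C)C)/C=C(/CC)C(=O)OC | intermediate
22 | (2Z,4R,6S,8S)-4-[(tert-butyldimethylsilyl)peroxy]-2,4,8-triethyl-6-methyldodec-2-en-1-ol | CCCC[C@H](CC)C[C@H](C)C[C@@](CC)(OO[Si](C)(C)C(C)(C)C)/C=C(/CC)CO | intermediate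
23 | (2Z,4R,6S,8S)-4-[(tert-butyldimethylsilyl)peroxy]-2,4,8-triethyl-6-methyldodec-2-enal | CCCC[C@H](CC)C[C@H](C)C[C@@](CC)(OO[Si](C)(C)C(C)(C)C)/C=C(/CC)C=O | intermediate
24 | (2Z,4R,6S,8S)-2,4,8-triethyl-4-hydroperoxy-6-methyldodec-2-enal | CCCC[C@H](CC)C[C@H](C)C[C@@](CC)(OO)/C=C(/CC)C=O | intermediate
25 | (6R)-4,6-diethyl-6-[(2S,4S)-4-ethyl-2-methyloctyl]-3,6-dihydro-1,2-dioxin-3-ol (both C3 epimers) | CCCC[C@H](CC)C[C@H](C)C[C@]1(CC)C=C(CC)C(O)OO1 | intermediate
26 | (6R)-4,6-diethyl-6-[(2S,4S)-4-ethyl-2-methyloctyl]-3-methoxy-3,6-dihydro-1,2-dioxine (both C3 epimers) | CCCC[C@H](CC)C[C@H](C)C[C@]1(CC)C=C(CC)C(OC)OO1 | intermediate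
27 | tert-butyl[(1-methoxyethenyl)oxy]dimethylsilane | C=C(OC)O[Si](C)(C)C(C)(C)C | starting material
28 | methyl 2-[(3R,6R)-4,6-diethyl-6-[(2S,4S)-4-ethyl-2-methyloctyl]-3,6-dihydro-1,2-dioxin-3-yl]acetate | CCCC[C@H](CC)C[C@H](C)C[C@]1(CC)C=C(CC)[C@@H](CC(=O)OC)OO1 | intermediate
29 | 2-[(3R,6R)-4,6-diethyl-6-[(2S,4S)-4-ethyl-2-methyloctyl]-3,6-dihydro-1,2-dioxin-3-yl]acetic acid | CCCC[C@H](CC)C[C@H](C)C[C@]1(CC)C=C(CC)[C@@H](CC(=O)O)OO1 | target

Total step count: 16.
Longest linear sequence: 14 steps (pent-2-yn-1-ol to 29: steps 2–9 and 11–16).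

Steps most likely to fail

1. Step 15. The ring peroxycarbenium ion is attacked with little facial preference, because its two faces differ only in ethyl versus the octyl chain on distant C6, so much of the material ends as the C3 epimer. The fallback replaces substrate control by reagent control. It sets out from 26. The chlorotitanium enolate of the N-acetyl derivative of 4-(propan-2-yl)-1,3-thiazolidine-2-thione (the enantiomer that gives the required 3R configuration; TiCl4, iPr2NEt, CH2Cl2, −78 °C, a further equivalent of TiCl4 to ionise the peroxyacetal) would be added to the same cation. This sulfur-chelated enolate has one face shielded and is known to tell apart the faces of oxocarbenium ions made from ordinary acetals, so the approach to C3 should be governed by the auxiliary and not by C6. This reactivity is established for ordinary acetals only and has not been tried on a peroxyacetal. The product would be 2-[(3R,6R)-4,6-diethyl-6-[(2S,4S)-4-ethyl-2-methyloctyl]-3,6-dihydro-1,2-dioxin-3-yl]-1-[4-(propan-2-yl)-2-sulfanylidene-1,3-thiazolidin-3-yl]ethan-1-one F1; the sense of induction is to be established on a first run. Mild LiOH hydrolysis of the imide releases the auxiliary and returns to the route at 29.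

2. Step 4. Diastereomeric purity at C8 is eroded by imperfect face selection of the catalyst, and iodide 9 is consumed by transfer of a methyl group in place of the isoalkyl group. The fallback separates the two events. It sets out from 5: the same zirconium-catalysed methylalumination is run to alane 11, which is oxidised with O2 instead of being coupled, giving (2S,4S)-4-ethyl-2-methyloctan-1-ol F2; unlike hydrocarbon 12, this alcohol can be freed from its C2 epimer before going on. I2, PPh3 and imidazole convert it into (2S,4S)-4-ethyl-1-iodo-2-methyloctane F3, and zinc dust with LiCl in THF gives [(2S,4S)-4-ethyl-2-methyloctyl]zinc iodide F4. A separate Negishi coupling of this zinc reagent with 9 under Pd(DPEphos)Cl2 catalysis returns to the route at 12, with no methyl group left to compete.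

3. Step 8. Silylation of the primary hydroxyl competes with silylation of the hydroperoxide, giving mixtures that cannot be cleaved cleanly in step 9. The fallback caps the primary hydroxyl before the peroxide exists. It sets out from 14: NaH and 4-methoxybenzyl chloride in THF give (2S,3R)-2-ethyl-2-[(2S,4S)-4-ethyl-2-methyloctyl]-3-{[(4-methoxyphenyl)methoxy]methyl}oxirane F5. Perhydrolysis as in step 7 gives (2R,3R,5S,7S)-3,7-diethyl-3-hydroperoxy-1-[(4-methoxyphenyl)methoxy]-5-methylundecan-2-ol F6, in which only a hindered secondary hydroxyl is left beside the hydroperoxide. TBSCl and Et3N then give (2R,3R,5S,7S)-3-[(tert-butyldimethylsilyl)peroxy]-3,7-diethyl-1-[(4-methoxyphenyl)methoxy]-5-methylundecan-2-ol F7, and oxidative removal of the benzyl ether with DDQ in wet CH2Cl2 returns to the route at 16.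

Further compounds
F1 | step 15 | 2-[(3R,6R)-4,6-diethyl-6-[(2S,4S)-4-ethyl-2-methyloctyl]-3,6-dihydro-1,2-dioxin-3-yl]-1-[4-(propan-2-yl)-2-sulfanylidene-1,3-thiazolidin-3-yl]ethan-1-one (the SMILES omits the configuration of the auxiliary) | CCCC[C@H](CC)C[C@H](C)C[C@]1(CC)C=C(CC)[C@@H](CC(=O)N2C(C(C)C)CSC2=S)OO1
F2 | step 4 | (2S,4S)-4-ethyl-2-methyloctan-1-ol | CCCC[C@H](CC)C[C@H](C)CO
F3 | step 4 | (2S,4S)-4-ethyl-1-iodo-2-methyloctane | CCCC[C@H](CC)C[C@H](C)CI
F4 | step 4 | [(2S,4S)-4-ethyl-2-methyloctyl]zinc iodide | CCCC[C@H](CC)C[C@H](C)C[Zn]I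
F5 | step 8 | (2S,3R)-2-ethyl-2-[(2S,4S)-4-ethyl-2-methyloctyl]-3-{[(4-methoxyphenyl)methoxy]methyl}oxirane | CCCC[C@H](CC)C[C@H](C)C[C@]1(CC)O[C@@H]1COCc1ccc(OC)cc1
F6 | step 8 | (2R,3R,5S,7S)-3,7-diethyl-3-hydroperoxy-1-[(4-methoxyphenyl)methoxy]-5-methylundecan-2-ol | CCCC[C@H](CC)C[C@H](C)C[C@@](CC)(OO)[C@H](O)COCc1ccc(OC)cc1
F7 | step 8 | (2R,3R,5S,7S)-3-[(tert-butyldimethylsilyl)peroxy]-3,7-diethyl-1-[(4-methoxyphenyl)methoxy]-5-methylundecan-2-ol | CCCC[C@H](CC)C[C@H](C)C[C@@](CC)(OO[Si](C)(C)C(C)(C)C)[C@H](O)COCc1ccc(OC)cc1
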